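**Retrosynthetic overview**
1. The chain A-CH2-B-CH2-C-CH2-D-CH2-E is symmetric about ring C. The two inner bridges are cut at the aryl-CH2 bonds of rings B and D that face ring C, leading back to a ring C bis(benzylic ester) of two identical ring A-B carboxylic acids.
2. The strategy rests on C3 of ring B and of ring D, the carbon facing ring C: it lies between the oxygen-bearing carbons C2 and C4, so a carboxyl group there is a 2,6-dioxygenated benzoate, twisted out of the ring plane and able to lose CO2 at palladium.
3. That carboxyl is carried as a formyl group until late. It blocks C3 while ring A is attached at C1 by reductive alkylation, and is then oxidised to the acid.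
4. All five rings come from butyrylphloroglucinol. No ring is closed anywhere: rings A and E arise by dearomatising gem-dimethylation, rings B, C and D from one benzylated dialdehyde.
5. Order of assembly: ring A, then A-B (identical to E-D), esterification to ring C, twofold CO2 extrusion, enol ether hydrolysis, hydrogenolysis.

Key step: step 9

Remark 1: double O-methylation of the ring A triketone (step 6) is assumed to give the cross-conjugated 3,5-dimethoxy-2,5-dienone, with both methoxy groups next to the CMe2 carbon. A regioisomeric bis(enol ether) would equally lack acidic hydrogen and would hydrolyse to the same triketone in step 10.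
Remark 2: in steps that convert three or more like groups (steps 3, 10, 11), and in the Duff reaction (step 2), whose aldehydes are released only on hydrolysis, partly converted species are not numbered.

Step 1
Reactants: 1 butyrylphloroglucinol
Product: 3 butyrylfilicinic acid (2-butanoyl-3,5-dihydroxy-4,4-dimethylcyclohexa-2,5-dien-1-one), via C-monomethyl intermediate 2 (not isolated)
Conditions: MeI (2.2 equiv), NaOMe (3 equiv), MeOH, 0 °C to 25 °C; then aqueous HCl
Reagents that add atoms: iodomethane, CI
Why: Alkylative dearomatisation of an acylphloroglucinol: the polyanion is C-methylated twice at one free ring carbon, the established way to acylfilicinic acids, and limiting MeI holds back further methylation at the second free carbon.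

Step 2
Reactants: 1 butyrylphloroglucinol
Product: 4 5-butanoyl-2,4,6-trihydroxybenzene-1,3-dicarbaldehyde
Conditions: hexamethylenetetramine (2.5 equiv), CF3CO2H, 90 °C; then 3 M HCl, 90 °C
Reagents that add atoms: hexamethylenetetramine, C1N2CN3CN1CN(C2)C3; water, O
Why: Duff formylation: the iminium ions from hexamethylenetetramine substitute both free ring carbons (the same conditions formylate phloroglucinol three times), and acid hydrolysis releases the two aldehydes.

Step 3
Reactants: 4 5-butanoyl-2,4,6-trihydroxybenzene-1,3-dicarbaldehyde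
Product: 5 2,4,6-tris(benzyloxy)-5-butanoylbenzene-1,3-dicarbaldehyde
Conditions: BnBr (4 equiv), K2CO3 (5 equiv), Bu4NI (cat.), DMF, 60 °C
Reagents that add atoms: benzyl bromide, BrCc1ccccc1
Why: Williamson etherification: the ring has no free carbon, so the chelated phenoxides can only O-alkylate, and excess BnBr in warm DMF should carry all three hindered hydroxyls to ethers.

Step 4
Reactants: 5 2,4,6-tris(benzyloxy)-5-butanoylbenzene-1,3-dicarbaldehyde
Product: 7 ring C diol 1-[2,4,6-tris(benzyloxy)-3,5-bis(hydroxymethyl)phenyl]butan-1-one, via hydroxy aldehyde 6 (not isolated)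
Conditions: NaBH4 (1.2 equiv), EtOH/CH2Cl2, -78 °C to -20 °C
Reagents that add atoms: none
Why: Chemoselective hydride reduction: at low temperature NaBH4 reduces both aldehydes far faster than the butyryl ketone, which is twisted out of the ring plane and shielded by two ortho benzyloxy groups.

Step 5
Reactants: 3 butyrylfilicinic acid; 5 2,4,6-tris(benzyloxy)-5-butanoylbenzene-1,3-dicarbaldehyde (2.5 equiv, surplus recovered)
Product: 9 ring A-CH2-ring B aldehyde with free ring A enols, via Knoevenagel arylidene 8 (not isolated)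
Conditions: L-proline (20 mol %), Hantzsch ester (diethyl 2,6-dimethyl-1,4-dihydropyridine-3,5-dicarboxylate, 1.2 equiv), CH2Cl2, 25 °C to 40 °C
Reagents that add atoms: none
Why: Organocatalytic three-component reductive alkylation (Knoevenagel condensation, then conjugate hydride transfer from the Hantzsch ester): the only C-H carbon of 3, between two enolised carbonyls, condenses with one formyl group of 5 and the arylidene triketone is reduced at once, so only the C-alkylated product can form, and the excess of 5 should keep its second formyl group untouched.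

Step 6
Reactants: 9 ring A-CH2-ring B aldehyde with free ring A enols
Product: 11 ring A bis(methyl enol ether) aldehyde, via mono(methyl enol ether) 10 (not isolated)
Conditions: TMSCHN2 (excess), MeOH/toluene, 0 °C to 25 °C
Reagents that add atoms: trimethylsilyldiazomethane, C[Si](C)(C)C=[N+]=[N-]
Why: O-methylation of acidic enols by a diazoalkane: proton transfer from the vinylogous acid and then from the chelated enol gives a methyldiazonium ion pair that collapses on oxygen, so no C-methylation is expected and the benzyl ethers, the ketone and the hindered aldehyde stay untouched.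

Step 7
Reactants: 11 ring A bis(methyl enol ether) aldehyde
Product: 12 protected ring A-B carboxylic acid
Conditions: NaClO2, NaH2PO4, 2-methyl-2-butene, t-BuOH/THF/H2O, 0 °C to 25 °C
Reagents that add atoms: sodium chlorite, [Na+].[O-]Cl=O
Why: Pinnick oxidation: chlorous acid converts the hindered aryl aldehyde to the acid near pH 4, where benzyl ethers and vinylogous methyl esters should survive, and 2-methyl-2-butene removes the hypochlorous acid.

Step 8
Reactants: 12 protected ring A-B carboxylic acid (2.2 equiv); 7 ring C diol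
Product: 14 ring C bis(benzylic ester) of two ring A-B acids, via monoester 13 (not isolated)
Conditions: PPh3, DIAD, THF, 0 °C to 25 °C
Reagents that add atoms: none
Why: Twofold Mitsunobu esterification: the alcohol is activated, not the crowded carboxyl carbon, so the 2,6-disubstituted benzoate attacks the benzylic oxyphosphonium carbon and hindrance at the acyl carbon does not matter.

Step 9
Reactants: 14 ring C bis(benzylic ester) of two ring A-B acids
Product: 16 fully protected pentamer (nine benzyl ethers, four methyl enol ethers), via half-coupled monoester 15 (not isolated)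
Conditions: Pd(OAc)2 (20 mol %), 1,1'-bis(diphenylphosphino)ferrocene (dppf, 22 mol %), 4 Å molecular sieves, anhydrous DMA/toluene, 110 °C, argon
Reagents that add atoms: none
Why: Proposed new method: Pd(OAc)2 is reduced by dppf to zerovalent palladium, which ionises each benzylic C-O bond of ring C (helped by its two ortho benzyloxy groups) to an η3-benzyl complex of divalent palladium that keeps the 2,6-bis(benzyloxy)benzoate as counter-ligand; this carboxylate, twisted out of the ring plane by its two ortho oxygens, loses CO2 by ipso-palladation to an aryl(benzyl)palladium species, and reductive elimination, favoured by the wide bite angle of dppf, forms the aryl-CH2 bond and returns zerovalent palladium. The closest known reaction types are the palladium-catalysed decarboxylative benzylation of benzyl esters of activated acids (β-keto acids, alkynoic acids) and the decarboxylative palladation of 2,6-dialkoxybenzoic acids used in decarboxylative Heck and biaryl couplings; joining the two on a benzyl arenecarboxylate is the untested part. No ring is closed and no stereocentre is formed. Coupling must win over protodecarboxylation and over crossover between molecules: the first is secured by a substrate without any O-H or other acidic hydrogen (all phenols are benzyl ethers, both triketones are bis(enol ethers)) in a dry medium, the second by the carboxylate staying on the palladium that holds the benzyl group, the two events at ring C following each other through 15. Since no free benzylic cation or quinone methide intervenes, the ring A-CH2-ring B bridges already present cannot be cleaved and re-formed.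

Step 10
Reactants: 16 fully protected pentamer
Product: 17 nona-O-benzyl pentamer with free ring A and ring E triketones
Conditions: 1 M HCl, THF, 40 °C
Reagents that add atoms: water, O
Why: Acid hydrolysis of vinylogous esters: protonation of the dienone carbonyls of rings A and E lets water add at the methoxy-bearing carbons and expel methanol, and with every phenol still benzylated no quinone methide can form, so the methylene bridges should not scramble.

Step 11
Reactants: 17 nona-O-benzyl pentamer with free ring A and ring E triketones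
Product: 18 target CNP0188003.0
Conditions: H2 (1 atm), palladium on carbon (10 % Pd/C), EtOAc/MeOH, 25 °C
Reagents that add atoms: none
Why: Hydrogenolysis of nine aryl benzyl ethers under neutral conditions, where the chelated aryl ketones and the enolised triketones of rings A and E should not be reduced.

**Compound list**
1 | butyrylphloroglucinol, 1-(2,4,6-trihydroxyphenyl)butan-1-one | CCCC(=O)c1c(O)cc(O)cc1O | starting material
2 | 1-(2,4,6-trihydroxy-3-methylphenyl)butan-1-one | CCCC(=O)c1c(O)cc(O)c(C)c1O | intermediate
3 | butyrylfilicinic acid, 2-butanoyl-3,5-dihydroxy-4,4-dimethylcyclohexa-2,5-dien-1-one | CCCC(=O)C1=C(O)C(C)(C)C(O)=CC1=O | intermediate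
4 | 5-butanoyl-2,4,6-trihydroxybenzene-1,3-dicarbaldehyde | CCCC(=O)c1c(O)c(C=O)c(O)c(C=O)c1O | intermediate
5 | 2,4,6-tris(benzyloxy)-5-butanoylbenzene-1,3-dicarbaldehyde | CCCC(=O)c1c(OCc2ccccc2)c(C=O)c(OCc2ccccc2)c(C=O)c1OCc1ccccc1 | intermediate
6 | 2,4,6-tris(benzyloxy)-3-butanoyl-5-(hydroxymethyl)benzaldehyde | CCCC(=O)c1c(OCc2ccccc2)c(C=O)c(OCc2ccccc2)c(CO)c1OCc1ccccc1 | intermediate
7 | ring C diol, 1-[2,4,6-tris(benzyloxy)-3,5-bis(hydroxymethyl)phenyl]butan-1-one | CCCC(=O)c1c(OCc2ccccc2)c(CO)c(OCc2ccccc2)c(CO)c1OCc1ccccc1 | intermediate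
8 | Knoevenagel arylidene, 2-butanoyl-3-hydroxy-4,4-dimethyl-6-{[2,4,6-tris(benzyloxy)-3-butanoyl-5-formylphenyl]methylidene}cyclohex-2-ene-1,5-dione (alkene geometry not defined) | CCCC(=O)C1=C(O)C(C)(C)C(=O)C(=Cc2c(OCc3ccccc3)c(C=O)c(OCc3ccccc3)c(C(=O)CCC)c2OCc2ccccc2)C1=O | intermediate
9 | 2,4,6-tris(benzyloxy)-3-butanoyl-5-[(5-butanoyl-2,4-dihydroxy-3,3-dimethyl-6-oxocyclohexa-1,4-dien-1-yl)methyl]benzaldehyde | CCCC(=O)C1=C(O)C(C)(C)C(O)=C(Cc2c(OCc3ccccc3)c(C=O)c(OCc3ccccc3)c(C(=O)CCC)c2OCc2ccccc2)C1=O | intermediate
10 | 2,4,6-tris(benzyloxy)-3-butanoyl-5-[(5-butanoyl-4-hydroxy-2-methoxy-3,3-dimethyl-6-oxocyclohexa-1,4-dien-1-yl)methyl]benzaldehyde | CCCC(=O)C1=C(O)C(C)(C)C(OC)=C(Cc2c(OCc3ccccc3)c(C=O)c(OCc3ccccc3)c(C(=O)CCC)c2OCc2ccccc2)C1=O | intermediate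
11 | 2,4,6-tris(benzyloxy)-3-butanoyl-5-[(5-butanoyl-2,4-dimethoxy-3,3-dimethyl-6-oxocyclohexa-1,4-dien-1-yl)methyl]benzaldehyde | CCCC(=O)C1=C(OC)C(C)(C)C(OC)=C(Cc2c(OCc3ccccc3)c(C=O)c(OCc3ccccc3)c(C(=O)CCC)c2OCc2ccccc2)C1=O | intermediate
12 | 2,4,6-tris(benzyloxy)-3-butanoyl-5-[(5-butanoyl-2,4-dimethoxy-3,3-dimethyl-6-oxocyclohexa-1,4-dien-1-yl)methyl]benzoic acid | CCCC(=O)C1=C(OC)C(C)(C)C(OC)=C(Cc2c(OCc3ccccc3)c(C(=O)O)c(OCc3ccccc3)c(C(=O)CCC)c2OCc2ccccc2)C1=O | intermediate
13 | ring C monoester: one hydroxymethyl group of 7 esterified with acid 12, the other free | CCCC(=O)C1=C(OC)C(C)(C)C(OC)=C(Cc2c(OCc9ccccc9)c(C(=O)OCc3c(OCc9ccccc9)c(CO)c(OCc9ccccc9)c(C(=O)CCC)c3OCc9ccccc9)c(OCc9ccccc9)c(C(=O)CCC)c2OCc9ccccc9)C1=O | intermediate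
14 | ring C bis(benzylic ester): both hydroxymethyl groups of 7 esterified with acid 12 | CCCC(=O)C1=C(OC)C(C)(C)C(OC)=C(Cc2c(OCc9ccccc9)c(C(=O)OCc3c(OCc9ccccc9)c(COC(=O)c4c(OCc9ccccc9)c(CC5=C(OC)C(C)(C)C(OC)=C(C(=O)CCC)C5=O)c(OCc9ccccc9)c(C(=O)CCC)c4OCc9ccccc9)c(OCc9ccccc9)c(C(=O)CCC)c3OCc9ccccc9)c(OCc9ccccc9)c(C(=O)CCC)c2OCc9ccccc9)C1=O | intermediate
15 | half-coupled monoester: ring B-CH2-ring C bridge formed, ring C-CH2-O-CO-ring D ester remaining | CCCC(=O)C1=C(OC)C(C)(C)C(OC)=C(Cc2c(OCc9ccccc9)c(Cc3c(OCc9ccccc9)c(COC(=O)c4c(OCc9ccccc9)c(CC5=C(OC)C(C)(C)C(OC)=C(C(=O)CCC)C5=O)c(OCc9ccccc9)c(C(=O)CCC)c4OCc9ccccc9)c(OCc9ccccc9)c(C(=O)CCC)c3OCc9ccccc9)c(OCc9ccccc9)c(C(=O)CCC)c2OCc9ccccc9)C1=O | intermediate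
16 | fully protected pentamer: nine benzyl ethers on rings B, C and D, four methyl enol ethers on rings A and E | CCCC(=O)C1=C(OC)C(C)(C)C(OC)=C(Cc2c(OCc9ccccc9)c(Cc3c(OCc9ccccc9)c(Cc4c(OCc9ccccc9)c(CC5=C(OC)C(C)(C)C(OC)=C(C(=O)CCC)C5=O)c(OCc9ccccc9)c(C(=O)CCC)c4OCc9ccccc9)c(OCc9ccccc9)c(C(=O)CCC)c3OCc9ccccc9)c(OCc9ccccc9)c(C(=O)CCC)c2OCc9ccccc9)C1=O | intermediate
17 | nona-O-benzyl pentamer with free ring A and ring E triketones | CCCC(=O)C1=C(O)C(C)(C)C(O)=C(Cc2c(OCc9ccccc9)c(Cc3c(OCc9ccccc9)c(Cc4c(OCc9ccccc9)c(CC5=C(O)C(C)(C)C(O)=C(C(=O)CCC)C5=O)c(OCc9ccccc9)c(C(=O)CCC)c4OCc9ccccc9)c(OCc9ccccc9)c(C(=O)CCC)c3OCc9ccccc9)c(OCc9ccccc9)c(C(=O)CCC)c2OCc9ccccc9)C1=O | intermediate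
18 | CNP0188003.0, pentameric butyrylphloroglucinol A-CH2-B-CH2-C-CH2-D-CH2-E (no stereocentres) | CCCC(=O)C1=C(O)C(C)(C)C(O)=C(Cc2c(O)c(Cc3c(O)c(Cc4c(O)c(CC5=C(O)C(C)(C)C(O)=C(C(=O)CCC)C5=O)c(O)c(C(=O)CCC)c4O)c(O)c(C(=O)CCC)c3O)c(O)c(C(=O)CCC)c2O)C1=O | target

**Step count**
Total: 11 steps. Longest linear sequence: 9 steps from compound 1 (steps 2, 3, 5, 6, 7, 8, 9, 10, 11).

**Steps most likely to fail**

Step 9 (Proposed new method). The aryl-palladium bond may be protonated after CO2 loss, the benzyl and aryl partners may exchange between palladium centres, or reductive elimination to the doubly ortho-flanked diarylmethane may be too slow. The fallback forms the same two bonds by Negishi coupling and sets out from acid 12 and diol 7. Decarboxylative iodination of 12 (I2, K3PO4, MeCN, 100 °C, known for 2,6-dialkoxybenzoic acids) would give the ring A-B aryl iodide F1. Diol 7 with SOCl2 (pyridine cat., CH2Cl2, 0 °C) would give the ring C bis(chloromethyl) compound F2. Zinc insertion into F2 (Zn dust, LiCl, THF, 25 °C) would give the ring C bis(benzylzinc chloride) F3. Coupling of F3 with two equivalents of F1 (Pd(OAc)2, SPhos, THF, 50 °C) returns to the protected pentamer 16, and the route resumes at step 10.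

Step 5. Knoevenagel condensation may be slow at a formyl group shielded by two ortho benzyloxy groups, or both formyl groups of 5 may condense. The fallback replaces condensation by alkylation and sets out from dialdehyde 5. Half-reduction (NaBH4, 0.3 equiv, EtOH/CH2Cl2, -78 °C) with isolation of hydroxy aldehyde 6 is followed by Appel bromination (CBr4, PPh3, CH2Cl2, 0 °C) to the benzylic bromide F4. C-benzylation of the lithium enolate of 3 with F4 (LiOt-Bu, THF/toluene, 0 °C to 25 °C) at its one free ring carbon returns to compound 9.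

Step 8. The electron-rich benzylic oxyphosphonium intermediate may ionise and be captured by the hydrazide, or the second esterification may stall. The fallback uses a preformed benzylic halide and sets out from diol 7. Appel bromination (CBr4, PPh3, CH2Cl2, 0 °C) would give the ring C bis(bromomethyl) compound F5. Alkylation of the cesium salt of acid 12 with F5 (Cs2CO3, DMF, 25 °C) returns to diester 14.

Further compounds
F1 | step 9 | ring A-B aryl iodide, iodine in place of the carboxyl group of 12 | CCCC(=O)C1=C(OC)C(C)(C)C(OC)=C(Cc2c(OCc3ccccc3)c(I)c(OCc3ccccc3)c(C(=O)CCC)c2OCc2ccccc2)C1=O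
F2 | step 9 | ring C bis(chloromethyl) compound, 1-[2,4,6-tris(benzyloxy)-3,5-bis(chloromethyl)phenyl]butan-1-one | CCCC(=O)c1c(OCc2ccccc2)c(CCl)c(OCc2ccccc2)c(CCl)c1OCc1ccccc1
F3 | step 9 | ring C bis(benzylzinc chloride) | CCCC(=O)c1c(OCc2ccccc2)c(C[Zn]Cl)c(OCc2ccccc2)c(C[Zn]Cl)c1OCc1ccccc1
F4 | step 5 | 2,4,6-tris(benzyloxy)-3-(bromomethyl)-5-butanoylbenzaldehyde | CCCC(=O)c1c(OCc2ccccc2)c(C=O)c(OCc2ccccc2)c(CBr)c1OCc1ccccc1
F5 | step 8 | ring C bis(bromomethyl) compound, 1-[2,4,6-tris(benzyloxy)-3,5-bis(bromomethyl)phenyl]butan-1-one | CCCC(=O)c1c(OCc2ccccc2)c(CBr)c(OCc2ccccc2)c(CBr)c1OCc1ccccc1
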